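- Ochre, charged with more free base than violet, holds less electrophile at 15.0 h: 48.1% against 55.4%. The new flasks, epsilon and gamma, differ in free base too.

| flask | electrophile | free base | protonated nucleophile | protic impurity | remark | time |
|---|---|---|---|---|---|---|
| violet | 0.050 M | 0.74 equiv | 3 equiv | 5 mM | run made earlier |  |
| ochre | 0.050 M | 1.1 equiv | 3 equiv | 5 mM | run made earlier |  |
| epsilon | 0.050 M | 1.00 equiv | 3.00 equiv | 5.00 mM |  | 20 h |
| gamma | 0.050 M | 1.30 equiv | 3.00 equiv | 5.00 mM |  | 20 h |

- violet (time / h: electrophile / %, target / %): 1.00: 87.8, 6.5; 2.50: 76.2, 16.5; 5.00: 70.5, 22.9; 8.00: 64.0, 28.9; 10.0: 62.0, 28.4; 15.0: 55.4, 33.3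
- ochre (time / h: electrophile / %, target / %): 1.00: 86.1, 8.7; 2.50: 72.7, 18.9; 5.00: 61.2, 29.4; 8.00: 55.7, 34.9; 10.0: 51.0, 39.8; 15.0: 48.1, 44.7

(standard deviation of a reading: 1 percentage point)

* part of the electrophile that has reacted at the end, epsilon
* part of the electrophile that has reacted at the end, gamma
* what raising the equivalents of free base from its lowest to its highest value here does to the part of the electrophile that has reacted (changes below 5 percentage points count as none) (it falls / no change / it rises)

- amounts and yields of target count crystals too
- given per volume of solution although it is solid: crystals
- the analysis behind the earlier runs scatters by 1 percentage point, standard deviation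
- steps that have been proposed: electrophile + nucleophile -> acid set free + target; nucleophile + acid set free <-> protonated nucleophile; acid set free + free base <-> salt of the base; crystals <-> target; electrophile + protic impurity -> quenched substrate; acid set free -> by-product carried off

- Free base, by hand: it frees nucleophile from protonated nucleophile. Each target then spends one nucleophile and frees one acid, which takes up a second unit of base. While acid stays in the flask, epsilon stands at 50.0% and gamma at 65.0% under the target ceiling Y, the free base equivalents charged divided by two. Readings at 15.0 h: ochre has 44.7% under its 55.0%, violet 33.3% under its 37.0%.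
- Time, by hand: target should creep as it nears Y. Ochre's readings gain 10 percentage points from 5.00 h to 10.0 h, then 4.9 points by 15.0 h.
- Protic impurity, by hand: as limiting reagent of the quench, it can claim a share q of 10.0% of the electrophile. The gaps between electrophile lost and target at the last readings, 7.2 points in ochre and 11 points in violet, lie on either side of it.
- While acid stays in the flask, Y plus q gives a ceiling on the reacted part of 60.0% in epsilon and 75.0% in gamma. This reckoning gives ceilings under that condition, not the forecast's values.
- The forecast says 55% for epsilon, 65% for gamma and it rises, on the ground that each target “uses two units of base capacity”.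
- The flasks give 54.3% in epsilon and 62.7% in gamma. With free base raised from its lowest to its highest value, the reacted part behaves so: it rises, by 8.3 points.

    electrophile + nucleophile → acid set free + target (k = 4.44 L mol⁻¹ h⁻¹)
    nucleophile + acid set free ⇌ protonated nucleophile, settled at all times (K = 1.50 × 10⁵ L mol⁻¹)
    acid set free + free base ⇌ salt of the base, settled at all times (K = 30000 L mol⁻¹)
    crystals ⇌ target, rate k4*(cs4 - [target]) while solid is left; crystals form when [target] > cs4 (solubility = 21.0 mM, k = 5.81 h⁻¹)
    electrophile + protic impurity → quenched substrate (k = 15.0 L mol⁻¹ h⁻¹)
    acid set free → by-product carried off (k = 0.365 h⁻¹)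

- At 20.0 h, target stands under Y in epsilon, 44.3%, and in gamma, 52.7%.
- A neighbour of gamma with 0.020 M protic impurity keeps the same Y and has 43.2% target, yet 82.9% has reacted, above the forecast's 65% for gamma.
- Neither flask has come to rest: by 200 h epsilon reaches 87.5% and gamma 92.5%. Epsilon's target then stands at 77.5%, past Y, and its by-product carried off has grown from 0.00120 M to 0.0333 M.

Readings and results were generated by integration for substances that don't exist; scatter was added.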